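**Plan**

- Rings: A is the 2,4-dihydroxyphenyl ketone ring, B the phenol ring of the biaryl, C the resorcinol ring of the biaryl, D the 4-hydroxyphenyl ring.
- Cuts: the six O–H bonds (back to O–Me), the aryl–C(=O) bond at position 5' of ring C, and in ring B the bond between carbons 1 and 6 and the bond between carbons 2 and 3.
- Enabling feature: ring B (carbon 1 carries the CH2CH2C(=O)Ar chain, carbon 3 carries ring C, carbon 4 carries OH) is the dehydro form of a 2-aryl-4-alkylcyclohex-2-enone. Carbons 1 and 2 are the α-carbon and carbonyl carbon of an aldehyde; carbons 3, 4, 5 and 6 are the benzylic carbon, the carbonyl carbon and the two vinyl carbons of a benzyl vinyl ketone.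
- Forward: aldehyde 8 (three steps) and enone 12 (two steps) are joined in one Michael–aldol annulation that closes ring B as cyclohexenone 15, which already holds the first dihydrochalcone chain and the biaryl carbon skeleton.
- Iodine in methanol then aromatises 15 to anisole 16, Friedel–Crafts acylation at position 5' of ring C adds the second dihydrochalcone unit, and BBr3 frees the six phenols.
- Stereochemistry: the target is achiral; the single sp3 stereocentre of 15 is formed as the racemate and disappears on aromatisation.

Key step: step 6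

Remark: since the target has no stereocentre, intermediates 7 and 13–15 are carried as racemates or diastereomer mixtures without consequence.

**Route**

Step 1
Reactants: 1 hex-5-enoic acid
Product: 3 N-methoxy-N-methylhex-5-enamide, via acyl imidazolide 2 (not isolated)
Conditions: CDI (1.1 equiv), CH2Cl2, 0 °C → rt; then MeNHOMe·HCl (1.2 equiv), rt
Reagents that add atoms: N,O-dimethylhydroxylamine hydrochloride, CNOC.Cl
Why: Carbonyldiimidazole activation gives the acyl imidazolide, which the amine acylates cleanly (CDI amidation), and the terminal alkene is inert to both reagents.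

Step 2
Reactants: 4 1-bromo-2,4-dimethoxybenzene; 3 N-methoxy-N-methylhex-5-enamide
Product: 6 1-(2,4-dimethoxyphenyl)hex-5-en-1-one, via 2,4-dimethoxyphenyllithium 5 (not isolated)
Conditions: n-BuLi (1.05 equiv), THF, −78 °C; then 3, −78 → 0 °C; 1 M HCl
Reagents that add atoms: none
Why: Bromine–lithium exchange places lithium only on the carbon that bore bromine, and the aryllithium adds once to the Weinreb amide because the chelated tetrahedral adduct persists until the acidic quench (Weinreb ketone synthesis).

Step 3
Reactants: 6 1-(2,4-dimethoxyphenyl)hex-5-en-1-one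
Product: 8 5-(2,4-dimethoxyphenyl)-5-oxopentanal, via ozonide 7 (not isolated)
Conditions: O3, CH2Cl2, −78 °C, Sudan Red 7B end point; then PPh3, −78 °C → rt
Reagents that add atoms: ozone, [O-][O+]=O
Why: Ozonolysis with reductive work-up cleaves the monosubstituted alkene, which reacts with ozone much faster than the acyl-deactivated dimethoxyarene, and the dye end point guards against excess ozone.

Step 4
Reactants: 9 (2,4-dimethoxyphenyl)acetic acid
Product: 11 2-(2,4-dimethoxyphenyl)-N-methoxy-N-methylacetamide, via acyl imidazolide 10 (not isolated)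
Conditions: CDI (1.1 equiv), CH2Cl2, 0 °C → rt; then MeNHOMe·HCl (1.2 equiv), rt
Reagents that add atoms: N,O-dimethylhydroxylamine hydrochloride, CNOC.Cl
Why: The same CDI amidation applies to the arylacetic acid, and the mild conditions without strong base avoid ketene formation from the activated arylacetyl unit.

Step 5
Reactants: 11 2-(2,4-dimethoxyphenyl)-N-methoxy-N-methylacetamide
Product: 12 1-(2,4-dimethoxyphenyl)but-3-en-2-one
Conditions: CH2=CHMgBr (1.5 equiv), THF, −20 → 0 °C; cannulated into 1 M HCl/Et2O at 0 °C; kept cold in solution over a trace of BHT and used at once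
Reagents that add atoms: vinylmagnesium bromide, C=C[Mg]Br
Why: Vinyl Grignard addition stops at the chelated adduct (Weinreb ketone synthesis), and the inverse quench into cold acid protonates the liberated N,O-dimethylhydroxylamine before it can add to the new vinyl ketone.

Step 6
Reactants: 8 5-(2,4-dimethoxyphenyl)-5-oxopentanal; 12 1-(2,4-dimethoxyphenyl)but-3-en-2-one
Product: 15 rac-2-(2,4-dimethoxyphenyl)-4-[3-(2,4-dimethoxyphenyl)-3-oxopropyl]cyclohex-2-en-1-one, via keto aldehyde 13 (not isolated), via hydroxy ketone 14 (not isolated)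
Conditions: pyrrolidine (20 mol %), AcOH (20 mol %), toluene, 0 °C → rt, 12 added slowly; then 4 Å MS, 80 °C
Reagents that add atoms: none
Why: Pyrrolidine converts aldehyde 8 into its enamine, which adds to the terminal carbon of enone 12 and is hydrolysed to keto aldehyde 13, so the bond between the chain-bearing carbon and the neighbouring ring CH2 is formed first. The benzylic methylene of 13, activated by both the aryl group and the ketone, then adds to the aldehyde in a 6-(enolendo)-exo-trig aldol closure to 14, and elimination of water through the enolate gives the aryl-conjugated enone 15. The closest known reaction type is the enamine (Stork) variant of the Robinson annulation, which turns aldehydes and vinyl ketones into 4-substituted cyclohex-2-enones. The only stereocentre that remains, position 4 of the cyclohexenone, is formed without control as the racemate and is erased in step 7, and those of 14 disappear on dehydration. The step needs closure through the benzylic carbon onto the aldehyde, which is secured because that carbon is the most acidic position and the aldehyde the most electrophilic carbonyl, while every alternative intramolecular aldol would give a four- or eight-membered ring or attack a ketone. Slow addition of 12 keeps its self-condensation below the rate of the cross Michael addition.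

Step 7
Reactants: 15 rac-2-(2,4-dimethoxyphenyl)-4-[3-(2,4-dimethoxyphenyl)-3-oxopropyl]cyclohex-2-en-1-one
Product: 16 1-(2,4-dimethoxyphenyl)-3-(2',4',6-trimethoxy-[1,1'-biphenyl]-3-yl)propan-1-one
Conditions: I2 (2 equiv), MeOH, reflux; aq. Na2S2O3
Reagents that add atoms: methanol, CO
Why: Iodine in refluxing methanol aromatises cyclohexenones to anisoles through the dimethyl ketal, the methoxydiene, iodination and loss of HI (iodine–methanol oxidative aromatisation), so the methoxy oxygen comes from methanol, and the aryl ketone and the electron-rich rings should be spared because iodination there is reversed by the HI formed whereas loss of HI from the six-membered ring is made irreversible by aromatisation.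

Step 8
Reactants: 16 1-(2,4-dimethoxyphenyl)-3-(2',4',6-trimethoxy-[1,1'-biphenyl]-3-yl)propan-1-one; 17 3-(4-methoxyphenyl)propanoic acid
Product: 19 1-(2,4-dimethoxyphenyl)-3-{2',4',6-trimethoxy-5'-[3-(4-methoxyphenyl)propanoyl]-[1,1'-biphenyl]-3-yl}propan-1-one, via acid chloride 18 (not isolated)
Conditions: 17 (1.2 equiv), (COCl)2, DMF (cat.), CH2Cl2, rt, evaporated; then 16, AlCl3 (3 equiv), CH2Cl2, 0 °C; ice/1 M HCl
Reagents that add atoms: none
Why: Friedel–Crafts acylation should go to position 5' of ring C, the only free position para to one methoxy group and ortho to another on a ring without an acyl group, whereas ring A is deactivated by its AlCl3-bound ketone, the anisole-type rings B and D are far less nucleophilic, closure of 18 to an indanone would need attack meta to its methoxy group, and any methyl ether lost to AlCl3 converges in step 9.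

Step 9
Reactants: 19 1-(2,4-dimethoxyphenyl)-3-{2',4',6-trimethoxy-5'-[3-(4-methoxyphenyl)propanoyl]-[1,1'-biphenyl]-3-yl}propan-1-one
Product: 20 1-(2,4-dihydroxyphenyl)-3-{2',4',6-trihydroxy-5'-[3-(4-hydroxyphenyl)propanoyl]-[1,1'-biphenyl]-3-yl}propan-1-one
Conditions: BBr3 (12 equiv), CH2Cl2, −78 °C → rt; then ice water
Reagents that add atoms: none
Why: BBr3 cleaves all six aryl methyl ethers by bromide attack on the methyl group of the borane–ether adduct (Lewis acid ether cleavage), those ortho to the ketones fastest through chelation, and the two saturated aryl ketones are returned unchanged on hydrolysis.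

**Compound list**

1 | hex-5-enoic acid | C=CCCCC(=O)O | starting material
2 | 1-(1H-imidazol-1-yl)hex-5-en-1-one | C=CCCCC(=O)n1ccnc1 | intermediate (not isolated)
3 | N-methoxy-N-methylhex-5-enamide | C=CCCCC(=O)N(C)OC | intermediate
4 | 1-bromo-2,4-dimethoxybenzene | COc1ccc(Br)c(OC)c1 | starting material
5 | (2,4-dimethoxyphenyl)lithium | [Li]c1ccc(OC)cc1OC | intermediate (not isolated)
6 | 1-(2,4-dimethoxyphenyl)hex-5-en-1-one | C=CCCCC(=O)c1ccc(OC)cc1OC | intermediate
7 | 1-(2,4-dimethoxyphenyl)-4-(1,2,4-trioxolan-3-yl)butan-1-one, racemic | COc1ccc(C(=O)CCCC2OCOO2)c(OC)c1 | intermediate (not isolated)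
8 | 5-(2,4-dimethoxyphenyl)-5-oxopentanal | O=CCCCC(=O)c1ccc(OC)cc1OC | intermediate
9 | (2,4-dimethoxyphenyl)acetic acid | OC(=O)Cc1ccc(OC)cc1OC | starting material
10 | 2-(2,4-dimethoxyphenyl)-1-(1H-imidazol-1-yl)ethan-1-one | O=C(Cc1ccc(OC)cc1OC)n1ccnc1 | intermediate (not isolated)
11 | 2-(2,4-dimethoxyphenyl)-N-methoxy-N-methylacetamide | CON(C)C(=O)Cc1ccc(OC)cc1OC | intermediate
12 | 1-(2,4-dimethoxyphenyl)but-3-en-2-one | C=CC(=O)Cc1ccc(OC)cc1OC | intermediate
13 | 6-(2,4-dimethoxyphenyl)-2-[3-(2,4-dimethoxyphenyl)-3-oxopropyl]-5-oxohexanal, racemic | O=CC(CCC(=O)c1ccc(OC)cc1OC)CCC(=O)Cc1ccc(OC)cc1OC | intermediate (not isolated)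
14 | 2-(2,4-dimethoxyphenyl)-4-[3-(2,4-dimethoxyphenyl)-3-oxopropyl]-3-hydroxycyclohexan-1-one, mixture of diastereomers | COc1ccc(C(=O)CCC2CCC(=O)C(c3ccc(OC)cc3OC)C2O)c(OC)c1 | intermediate (not isolated)
15 | 2-(2,4-dimethoxyphenyl)-4-[3-(2,4-dimethoxyphenyl)-3-oxopropyl]cyclohex-2-en-1-one, racemic | COc1ccc(C(=O)CCC2CCC(=O)C(c3ccc(OC)cc3OC)=C2)c(OC)c1 | intermediate
16 | 1-(2,4-dimethoxyphenyl)-3-(2',4',6-trimethoxy-[1,1'-biphenyl]-3-yl)propan-1-one | COc1ccc(C(=O)CCc2ccc(OC)c(-c3ccc(OC)cc3OC)c2)c(OC)c1 | intermediate
17 | 3-(4-methoxyphenyl)propanoic acid | COc1ccc(CCC(=O)O)cc1 | starting material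
18 | 3-(4-methoxyphenyl)propanoyl chloride | COc1ccc(CCC(Cl)=O)cc1 | intermediate (not isolated)
19 | 1-(2,4-dimethoxyphenyl)-3-{2',4',6-trimethoxy-5'-[3-(4-methoxyphenyl)propanoyl]-[1,1'-biphenyl]-3-yl}propan-1-one | COc1ccc(C(=O)CCc2ccc(OC)c(-c3cc(C(=O)CCc4ccc(OC)cc4)c(OC)cc3OC)c2)c(OC)c1 | intermediate
20 | 1-(2,4-dihydroxyphenyl)-3-{2',4',6-trihydroxy-5'-[3-(4-hydroxyphenyl)propanoyl]-[1,1'-biphenyl]-3-yl}propan-1-one (CID44566750) | O=C(CCc1ccc(O)c(-c2cc(C(=O)CCc3ccc(O)cc3)c(O)cc2O)c1)c1ccc(O)cc1O | target

**Step count**

Total: 9 steps. Longest linear sequence: 7 steps (steps 1, 2, 3, 6, 7, 8, 9, from hex-5-enoic acid).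

**Steps most likely to fail**

Step 6. Enone 12 is itself a Michael donor at its benzylic carbon, so its oligomerisation or self-annulation may outrun the cross addition, and the aldehyde may self-condense under amine catalysis. The fallback sets out from aldehyde 8 and brings the aryl group in by cross-coupling. Amine-catalysed Michael addition of 8 to but-3-en-2-one (pyrrolidine cat., toluene), which has no acidic benzylic position, should give 2-[3-(2,4-dimethoxyphenyl)-3-oxopropyl]-5-oxohexanal F1. Aldol condensation (KOH, MeOH, 0 °C → rt) should close it to 4-[3-(2,4-dimethoxyphenyl)-3-oxopropyl]cyclohex-2-en-1-one F2. α-Iodination (I2, pyridine, CH2Cl2) should give 4-[3-(2,4-dimethoxyphenyl)-3-oxopropyl]-2-iodocyclohex-2-en-1-one F3. Suzuki–Miyaura coupling of F3 with (2,4-dimethoxyphenyl)boronic acid (PdCl2(PhCN)2, AsPh3, Ag2O, THF/H2O, rt) comes back to the route at 15.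

Step 7. Ketalisation of the hindered 2-aryl enone may be slow, so that conjugate addition of methanol, partial aromatisation to a phenol/ether mixture or ring iodination intervene. The fallback sets out from 15 and uses catalytic dehydrogenation instead of halogenation. Aerobic dehydrogenation (Pd(OCOCF3)2 5 mol %, 2-(dimethylamino)pyridine 10 mol %, TsOH 20 mol %, O2 1 atm, DMSO, 80 °C), stopped at full conversion of 15 to limit dehydrogenation of the side chain, should give 1-(2,4-dimethoxyphenyl)-3-(6-hydroxy-2',4'-dimethoxy-[1,1'-biphenyl]-3-yl)propan-1-one F4. O-Methylation of F4 (MeI, K2CO3, acetone, reflux) comes back to the route at 16.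

Step 8. The acylium ion may cyclise to the indanone, acylate a less activated ring or add twice, and AlCl3 may strip methyl ethers and complicate isolation. The fallback sets out from 16 and replaces the acylation by halogenation and carbonylative coupling. Iodination with N-iodosuccinimide and catalytic CF3CO2H in MeCN, a weaker and more selective electrophile used without Lewis acid, should give 1-(2,4-dimethoxyphenyl)-3-(5'-iodo-2',4',6-trimethoxy-[1,1'-biphenyl]-3-yl)propan-1-one F5. Hydroboration of 4-methoxystyrene with 9-BBN (THF, rt) should give 9-[2-(4-methoxyphenyl)ethyl]-9-borabicyclo[3.3.1]nonane F6. Carbonylative Suzuki–Miyaura coupling of F5 with F6 (CO 1 atm, Pd(PPh3)4, K3PO4, dioxane, 60 °C) comes back to the route at 19.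

**Further compounds**

F1 | step 6 | 2-[3-(2,4-dimethoxyphenyl)-3-oxopropyl]-5-oxohexanal, racemic | CC(=O)CCC(C=O)CCC(=O)c1ccc(OC)cc1OC
F2 | step 6 | 4-[3-(2,4-dimethoxyphenyl)-3-oxopropyl]cyclohex-2-en-1-one, racemic | COc1ccc(C(=O)CCC2CCC(=O)C=C2)c(OC)c1
F3 | step 6 | 4-[3-(2,4-dimethoxyphenyl)-3-oxopropyl]-2-iodocyclohex-2-en-1-one, racemic | COc1ccc(C(=O)CCC2CCC(=O)C(I)=C2)c(OC)c1
F4 | step 7 | 1-(2,4-dimethoxyphenyl)-3-(6-hydroxy-2',4'-dimethoxy-[1,1'-biphenyl]-3-yl)propan-1-one | COc1ccc(C(=O)CCc2ccc(O)c(-c3ccc(OC)cc3OC)c2)c(OC)c1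
F5 | step 8 | 1-(2,4-dimethoxyphenyl)-3-(5'-iodo-2',4',6-trimethoxy-[1,1'-biphenyl]-3-yl)propan-1-one | COc1ccc(C(=O)CCc2ccc(OC)c(-c3cc(I)c(OC)cc3OC)c2)c(OC)c1
F6 | step 8 | 9-[2-(4-methoxyphenyl)ethyl]-9-borabicyclo[3.3.1]nonane | COc1ccc(CCB2C3CCCC2CCC3)cc1
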